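Both halves of the target end in the same array, a (Z)-3-butylidenebutenolide (C1, O2, C3, C3a, C7a and the primed set) sitting on a tetrasubstituted ring alkene: C3a=C7a in ring A, C3a′=C7a′ in the bicyclo[2.2.2]octene. The plan exploits this repeat by cutting C1–C7a, C1–O2, C1′–C7a′ and C1′–O2′ together. One twofold palladium-catalysed carbonylation closes lactones A and B at the very end. In each half the enolate oxygen of the cis pentanoyl group intercepts the acylpalladium unit. The precursor is tricycle 16: OTf on C7a and C7a′, pentanoyl on C3a and C3a′, OTBS on C6′. Its core comes from an enantioselective Diels–Alder reaction followed by an aldol bridge closure.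

Key step: step 12

Locants and target check: phthalide numbering is used for every compound. C7′ and C4′ are the bridgeheads of the bicyclo[2.2.2]octene, whose bridges are C7a′=C3a′, C6′–C5′ and C6–C7. The target is (6S,7R,4′R,6′S,7′S) with both C3=C8 alkenes Z. Ring A is cis-fused at C6–C7 and lies syn to the C5′–C6′ bridge. The C6′ oxygen points toward the C7a′–C3a′ bridge.

Assumption: the (S)-oxazaborolidine is taken to give 6 by the usual enone picture (boron on the carbonyl lone pair syn to C7–H, one alkene face covered by a phenyl group); both antipodes of the catalyst are sold, so the (R)-form is used if the sense proves opposite.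

Step 1
Reactants: 1 3-(tert-butyldimethylsilyloxy)propanal; 2 1-(triphenylphosphoranylidene)propan-2-one
Product: 3 (E)-6-(tert-butyldimethylsilyloxy)hex-3-en-2-one
Conditions: CH2Cl2, rt
Reagents that add atoms: 1-(triphenylphosphoranylidene)propan-2-one 2, CC(=O)C=P(c1ccccc1)(c1ccccc1)c1ccccc1
Why: Wittig olefination with a ketone-stabilised ylide is reliably E-selective and mild enough for the β-silyloxy aldehyde, and the six chain carbons of 3 become C7′, C7a′, C3a′, C4′, C5′ and C6′.

Step 2
Reactants: 3 (E)-6-(tert-butyldimethylsilyloxy)hex-3-en-2-one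
Product: 4 (3E)-6-(tert-butyldimethylsilyloxy)-2-(triisopropylsilyloxy)hexa-1,3-diene
Conditions: iPr3SiOTf, Et3N, Et2O, 0 °C
Reagents that add atoms: triisopropylsilyl triflate, CC(C)[Si](C(C)C)(C(C)C)OS(=O)(=O)C(F)(F)F
Why: Soft enolisation with a silyl triflate and a tertiary amine removes a methyl proton (the kinetic, cross-conjugated site) and silylates oxygen, a standard entry to 2-silyloxy-1,3-dienes that leaves the E alkene in place.

Step 3
Reactants: 4 (3E)-6-(tert-butyldimethylsilyloxy)-2-(triisopropylsilyloxy)hexa-1,3-diene; 5 cyclohex-2-en-1-one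
Product: 6 (4aR,8S,8aR)-8-[2-(tert-butyldimethylsilyloxy)ethyl]-6-(triisopropylsilyloxy)-3,4,4a,5,8,8a-hexahydronaphthalen-1(2H)-one (cis-decalin; H-6, H-7 and H-4′ all cis)
Conditions: (S)-tetrahydro-1-(2-methylphenyl)-3,3-diphenyl-1H,3H-pyrrolo[1,2-c][1,3,2]oxazaborole (20 mol %), HN(SO2CF3)2 (18 mol %), CH2Cl2, −40 °C
Reagents that add atoms: none
Why: Enantioselective Diels–Alder reaction under chiral oxazaborolidinium Lewis acid catalysis, in which the nucleophilic CH2 terminus (C7′) of the 2-silyloxydiene bonds to the enone β-carbon C6 and C4′ bonds to C7, the endo approach of the E-diene places H-6, H-7 and H-4′ all cis, and the catalyst covers one enone face and so fixes the absolute configuration of C6, C7 and C4′.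

Step 4
Reactants: 6 Diels–Alder adduct
Product: 7 C7a-methylidene analogue of 6 (C7a=O replaced by C7a=CH2; C6, C7 and C4′ unchanged)
Conditions: Cp2TiMe2, toluene, 70 °C, dark
Reagents that add atoms: dimethyltitanocene, [CH3-].[CH3-].[CH-]1C=CC=C1.[CH-]1C=CC=C1.[Ti+4]
Why: Petasis methylenation through Cp2Ti=CH2 is non-basic, so the epimerisable C7 is untouched, and the C7a=CH2 group masks the ring A ketone through steps 5 to 8, which removes the competing six-membered aldol of C3a onto C6′, the retro-Michael path and any drift at C7.

Step 5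
Reactants: 7 C7a-methylidene bis(silyl) compound
Product: 8 cis-fused 4-(2-hydroxyethyl)-5-methylideneoctahydronaphthalen-2(1H)-one (C7a′ ketone, C6′ primary alcohol; C6, C7 and C4′ unchanged)
Conditions: Bu4NF, AcOH, THF, 0 °C to rt
Reagents that add atoms: none
Why: Fluoride-induced desilylation cleaves the silyl enol ether and the primary silyl ether in one operation, while acetic acid keeps the medium near neutral and no stereocentre is touched.

Step 6
Reactants: 8 keto alcohol
Product: 9 2-(8-methylidene-3-oxodecahydronaphthalen-1-yl)acetaldehyde (C6′ aldehyde; C6, C7 and C4′ unchanged)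
Conditions: Dess–Martin periodinane, CH2Cl2, 0 °C to rt
Reagents that add atoms: none
Why: Dess–Martin oxidation takes the primary alcohol to the aldehyde under neutral conditions that spare the 1,1-disubstituted alkene and the ketone.

Step 7
Reactants: 9 keto aldehyde
Product: 10 12-hydroxy-3-methylidenetricyclo[6.2.2.0(2,7)]dodecan-9-one (new C7′–C6′ bond; ring A syn to the C5′–C6′ bridge, OH on C6′ toward the C7a′ carbonyl bridge; 6′S,7′R)
Conditions: K2CO3, MeOH (dilute), 0 °C to rt
Reagents that add atoms: none
Why: In this reversible intramolecular aldol addition only the C7′ enolate of the single ketone can reach C6′ (C3a′ would give a cyclobutane), attack is possible only on the ring face that carries the C4′ side chain, which sets C7′, the carbinol C6′ settles as the epimer with OH next to the carbonyl bridge and anti to C6 (the other epimer clashes with C5 of ring A), and dehydration is excluded at a bridgehead.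

Step 8
Reactants: 10 tricyclic aldol
Product: 11 12-(tert-butyldimethylsilyloxy)-3-methylidenetricyclo[6.2.2.0(2,7)]dodecan-9-one
Conditions: tBuMe2SiOTf, 2,6-lutidine, CH2Cl2, −78 to 0 °C
Reagents that add atoms: tert-butyldimethylsilyl triflate, CC(C)(C)[Si](C)(C)OS(=O)(=O)C(F)(F)F
Why: O-Silylation of the hindered secondary alcohol with a silyl triflate proceeds with retention at C6′ and shuts off the retro-aldol path before the second ketone is released.

Step 9
Reactants: 11 silylated methylidene ketone
Product: 13 12-(tert-butyldimethylsilyloxy)tricyclo[6.2.2.0(2,7)]dodecane-3,9-dione, via spiro-ozonide 12 (not isolated)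
Conditions: O3, CH2Cl2, −78 °C; then Me2S, −78 °C to rt
Reagents that add atoms: ozone, [O-][O+]=O
Why: Ozonolysis with reductive work-up cleaves the only alkene and returns the C7a ketone, and C7 is now safe because a cis fusion is the only low-strain way to join ring A to the bicyclo[2.2.2]octane.

Step 10
Reactants: 13 tricyclic C7a,C7a′-diketone; 14 pentanoyl chloride
Product: 15 4,10-dipentanoyl derivative of 13, drawn as the bis(enol) (pentanoyl on C3a and C3a′)
Conditions: MgBr2·OEt2, iPr2NEt, CH2Cl2, 0 °C to rt; dilute HCl work-up
Reagents that add atoms: pentanoyl chloride 14, CCCCC(=O)Cl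
Why: In this soft-enolisation Claisen-type C-acylation C7a′ can enolise only toward C3a′ (a bridgehead enolate at C7′ is geometrically forbidden), C7a gives a stable product only through the CH2 carbon C3a, the magnesium β-diketonate chelates favour C- over O-acylation and stop further reaction, and the new C3a and C3a′ centres vanish in the enol form.

Step 11
Reactants: 15 bis(β-diketone)
Product: 16 12-(tert-butyldimethylsilyloxy)-4,10-dipentanoyltricyclo[6.2.2.0(2,7)]dodeca-3,9-diene-3,9-diyl bis(trifluoromethanesulfonate) (OTf on C7a and C7a′)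
Conditions: (CF3SO2)2O, iPr2NEt, CH2Cl2, −78 °C
Reagents that add atoms: triflic anhydride, O=S(=O)(OS(=O)(=O)C(F)(F)F)C(F)(F)F
Why: O-Sulfonylation of 1,3-diketone enolates (vinylogous acyl triflate formation) should follow the endocyclic enol that six-membered rings prefer over an exocyclic alkylidene, so OTf ends on C7a and C7a′, where the ring holds it cis to the pentanoyl group, and no stereocentre is created.

Step 12
Reactants: 16 bis(enol triflate); 17 carbon monoxide
Product: 18 C6′ tert-butyldimethylsilyl ether of the target (both (Z)-butylidene lactones in place)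
Conditions: Pd(PPh3)4 (10 mol %), CO (1 atm), iPr2NEt, dry DMF, 50 °C
Reagents that add atoms: carbon monoxide 17, [C-]#[O+]
Why: Zerovalent palladium inserts into the C7a–OTf and C7a′–OTf bonds, CO migrates into each vinyl–palladium bond (new C1–C7a and C1′–C7a′), the hindered amine enolises the adjacent pentanoyl ketone toward C8 or C8′, and the enolate oxygen attacks the acyl carbon (new C1–O2 and C1′–O2′) with release of zerovalent palladium and ammonium triflate. The closest known reaction type is the carbonylative cyclisation of (Z)-β-iodoenones and 2-halophenyl alkyl ketones, in which an acylpalladium is trapped by an internal enolate oxygen to give (Z)-γ-alkylidenebutenolides or (Z)-3-alkylidenephthalides, merged here with the routine carbonylation of vinyl triflates. Lactone A and lactone B each close in the 5-exo-trig mode at the acyl carbon. No stereocentre is formed and C6, C7, C4′, C6′ and C7′ are spectators, while each new C3=C8 alkene should be Z because allylic strain turns the propyl group of the enolate away from C4H2 (ring A) or from the bridgehead C4′–H, which is also the more stable product geometry. The step needs O- over C-trapping (attack through C8 would give a cyclopentene-1,3-dione) and ring closure over capture by outside nucleophiles; the ring alkenes hold acylpalladium and ketone cis and coplanar, the harder oxygen terminus reacts with the acyl unit, and a dry, alcohol-free medium with a non-nucleophilic base leaves no competitor. Neither vinylpalladium has a β-hydrogen that can be eliminated, the C6′ oxygen is silylated, and both sites carry the same array, so one set of conditions serves both.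

Step 13
Reactants: 18 C6′ silyl ether
Product: 19 target, (6S,7R,4′R,6′S,7′S; 3Z,3′Z)
Conditions: HF·pyridine, pyridine, THF, 0 °C to rt
Reagents that add atoms: none
Why: Buffered fluoride desilylation breaks the O–Si bond only, so C6′ keeps its configuration, and the weakly acidic medium spares the base-labile enol lactones.

Compound list
1 | 3-(tert-butyldimethylsilyloxy)propanal | O=CCCO[Si](C)(C)C(C)(C)C | starting material
2 | 1-(triphenylphosphoranylidene)propan-2-one | CC(=O)C=P(c1ccccc1)(c1ccccc1)c1ccccc1 | starting material
3 | (E)-6-(tert-butyldimethylsilyloxy)hex-3-en-2-one | CC(=O)/C=C/CCO[Si](C)(C)C(C)(C)C | intermediate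
4 | (3E)-6-(tert-butyldimethylsilyloxy)-2-(triisopropylsilyloxy)hexa-1,3-diene | C=C(O[Si](C(C)C)(C(C)C)C(C)C)/C=C/CCO[Si](C)(C)C(C)(C)C | intermediate
5 | cyclohex-2-en-1-one | O=C1C=CCCC1 | starting material
6 | all-cis Diels–Alder adduct (4aR,8S,8aR) | O=C2CCC[C@@H]1CC(O[Si](C(C)C)(C(C)C)C(C)C)=C[C@H](CCO[Si](C)(C)C(C)(C)C)[C@H]21 | intermediate
7 | C7a-methylidene analogue of 6 | C=C2CCC[C@@H]1CC(O[Si](C(C)C)(C(C)C)C(C)C)=C[C@H](CCO[Si](C)(C)C(C)(C)C)[C@H]21 | intermediate
8 | keto alcohol | C=C2CCC[C@@H]1CC(=O)C[C@H](CCO)[C@H]21 | intermediate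
9 | keto aldehyde | C=C2CCC[C@@H]1CC(=O)C[C@H](CC=O)[C@H]21 | intermediate
10 | tricyclic aldol | C=C2CCC[C@@H]1[C@H]3C(=O)C[C@H](C[C@@H]3O)[C@H]21 | intermediate
11 | silylated tricyclic aldol | C=C2CCC[C@@H]1[C@H]3C(=O)C[C@H](C[C@@H]3O[Si](C)(C)C(C)(C)C)[C@H]21 | intermediate
12 | spiro-ozonide at C7a (spiro centre undefined) | C1OOC2(O1)CCC[C@@H]1[C@H]3C(=O)C[C@H](C[C@@H]3O[Si](C)(C)C(C)(C)C)[C@H]21 | intermediate
13 | tricyclic C7a,C7a′-diketone | O=C2CCC[C@@H]1[C@H]3C(=O)C[C@H](C[C@@H]3O[Si](C)(C)C(C)(C)C)[C@H]21 | intermediate
14 | pentanoyl chloride | CCCCC(=O)Cl | starting material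
15 | bis(β-diketone), bis(enol) form | OC2=C(C(=O)CCCC)CC[C@@H]1[C@H]3C(O)=C(C(=O)CCCC)[C@H](C[C@@H]3O[Si](C)(C)C(C)(C)C)[C@H]21 | intermediate
16 | bis(enol triflate) bis(pentanoyl) tricycle | FC(F)(F)S(=O)(=O)OC2=C(C(=O)CCCC)CC[C@@H]1[C@H]3C(OS(=O)(=O)C(F)(F)F)=C(C(=O)CCCC)[C@H](C[C@@H]3O[Si](C)(C)C(C)(C)C)[C@H]21 | intermediate
17 | carbon monoxide | [C-]#[O+] | starting material
18 | C6′ TBS ether of the target | CCC/C=C1\OC(=O)C2=C1CC[C@@H]1[C@H]3C4=C(/C(=C/CCC)OC4=O)[C@H](C[C@@H]3O[Si](C)(C)C(C)(C)C)[C@H]21 | intermediate
19 | CNP0289078.1 | CCC/C=C1\OC(=O)C2=C1CC[C@@H]1[C@H]3C4=C(/C(=C/CCC)OC4=O)[C@H](C[C@@H]3O)[C@H]21 | target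

Total step count: 13. Longest linear sequence: 13 steps (1 to 19).

Steps most likely to fail

Step 12. An acylpalladium unit may be intercepted through C8 or by traces of water. The reaction may stall after the first closure because the C7a′ site is crowded by the bridgehead and the silyl ether. The alkene geometry may also erode on prolonged heating. The fallback separates C–C from C–O bond formation.
- Setting out from 16, both triflates are methoxycarbonylated (Pd(OAc)2, 1,1′-bis(diphenylphosphino)ferrocene, CO, MeOH, Et3N, DMF) to the bis(methyl ester) F1.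
- LiOH in aqueous THF then gives the bis(keto acid), which rests as its ring tautomer, the bis(3-butyl-3-hydroxybutenolide) F2.
- Acetylation and elimination (Ac2O, pyridine, gentle warming) dehydrates both hemiketals toward C8 and C8′ to the more stable Z alkenes, and the route is rejoined at 18.

Step 3. Cyclohexenone is a sluggish dienophile. The diene may be protodesilylated by the strong acid, and a stepwise Michael pathway could erode endo and facial selectivity. The fallback gives up catalytic induction for a late resolution.
- From 4 and 5, achiral AlBr3/AlMe3 in toluene should give the racemate, that is 6 together with the antipodal adduct F3.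
- Steps 4 to 7 are run on the racemate and carry along the antipodal methylidene compound F4, the antipodal keto alcohol F5, the antipodal keto aldehyde F6 and the antipodal aldol F7.
- Candida antarctica lipase B with vinyl acetate in tBuOMe should acylate the (6′R)-alcohol to the antipodal acetate F8 and leave the (6′S)-alcohol, which is separated by chromatography. The route is rejoined at 10.

Step 11. Sulfonylation may occur at the pentanoyl oxygen, above all on the bicyclic half. That would give an exocyclic enol triflate which cannot lactonise. The fallback fixes the position of the leaving group by the way it is introduced, and it also bypasses step 10.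
- From 13, twofold Vilsmeier–Haack–Arnold bromoformylation (PBr3, DMF, CHCl3) puts bromine on the former carbonyl carbons and gives the bis(β-bromo enal) F9.
- BuMgCl in THF at −78 °C adds to both aldehydes to give the bis(allylic alcohol) F10.
- Dess–Martin oxidation gives the bis(β-bromo enone) F11, which has the same carbon skeleton as 16.
- F11 is submitted to the conditions of step 12 (Pd(PPh3)4, CO, iPr2NEt, DMF), and the route is rejoined at 18.

Further compounds
F1 | step 12 | bis(methyl ester) (CO2Me on C7a and C7a′) | COC(=O)C2=C(C(=O)CCCC)CC[C@@H]1[C@H]3C(C(=O)OC)=C(C(=O)CCCC)[C@H](C[C@@H]3O[Si](C)(C)C(C)(C)C)[C@H]21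
F2 | step 12 | bis(3-butyl-3-hydroxybutenolide) (C3 and C3′ undefined) | CCCCC1(O)OC(=O)C2=C1CC[C@@H]1[C@H]3C4=C(C(O)(CCCC)OC4=O)[C@H](C[C@@H]3O[Si](C)(C)C(C)(C)C)[C@H]21
F3 | step 3 | antipodal adduct (antipode of 6) | O=C2CCC[C@H]1CC(O[Si](C(C)C)(C(C)C)C(C)C)=C[C@@H](CCO[Si](C)(C)C(C)(C)C)[C@@H]21
F4 | step 3 | antipodal methylidene compound (antipode of 7) | C=C2CCC[C@H]1CC(O[Si](C(C)C)(C(C)C)C(C)C)=C[C@@H](CCO[Si](C)(C)C(C)(C)C)[C@@H]21
F5 | step 3 | antipodal keto alcohol (antipode of 8) | C=C2CCC[C@H]1CC(=O)C[C@@H](CCO)[C@@H]21
F6 | step 3 | antipodal keto aldehyde (antipode of 9) | C=C2CCC[C@H]1CC(=O)C[C@@H](CC=O)[C@@H]21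
F7 | step 3 | antipodal aldol (antipode of 10) | C=C2CCC[C@H]1[C@@H]3C(=O)C[C@@H](C[C@H]3O)[C@@H]21
F8 | step 3 | antipodal acetate (acetate of F7) | C=C2CCC[C@H]1[C@@H]3C(=O)C[C@@H](C[C@H]3OC(C)=O)[C@@H]21
F9 | step 11 | bis(β-bromo enal) | BrC2=C(C=O)CC[C@@H]1[C@H]3C(Br)=C(C=O)[C@H](C[C@@H]3O[Si](C)(C)C(C)(C)C)[C@H]21
F10 | step 11 | bis(allylic alcohol) (carbinol centres undefined) | BrC2=C(C(O)CCCC)CC[C@@H]1[C@H]3C(Br)=C(C(O)CCCC)[C@H](C[C@@H]3O[Si](C)(C)C(C)(C)C)[C@H]21
F11 | step 11 | bis(β-bromo enone) | BrC2=C(C(=O)CCCC)CC[C@@H]1[C@H]3C(Br)=C(C(=O)CCCC)[C@H](C[C@@H]3O[Si](C)(C)C(C)(C)C)[C@H]21
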